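## The problem

The target is a cis,cis-germacranolide: a cyclodeca-1(10),4-diene whose two trisubstituted ring alkenes both hold their ring neighbours cis. C2 and C9 are cis across C1=C10, which carries the C14 methyl ester; C3 and C6 are cis across C4=C5, which carries the C15 methyl. The ring is fused trans across C6–C7 to an α-methylene-γ-butyrolactone (C11, C12, C13).

Four contiguous stereocentres run from C6 to C9 (6R,7S,8S,9S): the lactone oxygen, the ring fusion, the angelate and a free secondary alcohol. C8 is a simple oxygenated centre that can be bought and can bias C7. C6 and C7 are adjacent and can be set in one operation. C9 has only C8 to lean on.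

Several groups will not survive rough treatment. The methylene lactone is a Michael acceptor. The angelate isomerises to the tiglate with base or nucleophilic catalysts and can shift to the C9 hydroxyl. The lactone can move from O6 to a free O8. The C6–O bond is allylic.

A ten-membered ring costs entropy and transannular strain, so it should be closed late, on a chain whose two alkenes already have their geometry.

The feature that opens the route is the C5–C8 segment. With the ring opened and C4=C5 traced back to a C5 carbonyl, C6 (oxygen) and C7 (the C11 branch) are the α- and β-carbons of a C5 aldehyde, and the γ-carbon C8 is C2 of glyceraldehyde. Such an enal takes a carbon nucleophile at C7 through its iminium ion and an oxygen electrophile at C6 through the enamine that follows.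

## Retrosynthesis

**C9–C10.** The ring of 23 is opened between C9 and C10 to give iodo aldehyde 22. Cutting here, and not at C5–C6 or C2–C3, lets the lactone, the methylene group, the C14 ester and the angelate stand in final form before the ring exists, so ring closure is the last step. 22 is an open chain with both alkenes defined. The forward reaction is an intramolecular Nozaki–Hiyama–Kishi addition. It must keep the C1=C10 geometry and add to the Si face of the aldehyde to give the 9S alcohol.

**Periphery and C1=C10.** 22 goes back to diol 18 by functional-group changes: the C9 aldehyde from the primary silyl ether of 21, the angelate from alcohol 19 and acid 20, the silyl ether from 18. The C1=C10 bond of 18 is then cut as a Wittig disconnection into aldehyde 16 and ylide 17, which is iodinated in the flask. This brings C10, C14 and the iodine in one commercial piece and gives the Z iodoenoate directly. A route through a protected C14 alcohol would need extra oxidation steps. The forward steps must tell the primary from the secondary hydroxyl and must not isomerise the angelate.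

**C3–C4.** Aldehyde 16 is the hydrolysis product of bis-acetal 15, which is cut between C3 and C4 into alkenyl iodide 13 and zinc reagent 14. An sp2–sp3 coupling with retention passes the geometry of 13 on to the trisubstituted alkene. Building C4=C5 by olefination with the whole C1–C3 chain attached would give poor control at a trisubstituted alkene. 13 carries only C4–C9 and C11–C13. The coupling has to leave the methylene lactone alone.

**Lactone and methylene.** 13 comes from α-carboxy lactone 11 by decarboxylative methylenation, and 11 from benzoate diester 9 by hydrolysis and closure of O6 on one malonate carbonyl. This uses both ester groups of the malonate: one becomes C12, the other leaves as carbon dioxide when C13 enters. No lactone enolate is needed. It is done early because hydrolysis would not spare the later esters.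

**C4=C5.** 9 is cut at C4=C5 into aldehyde 7 and phosphonium salt 8 (iodoethylidene Wittig). An ester-forming Z-olefination was rejected: a C3 ester cis to O6 would close a butenolide once the benzoate is removed, and it could not be reduced beside the malonate. The iodide serves as the handle for C3 instead. The olefination must be Z-selective and must not epimerise C6.

**C7–C11 and C6–O (key step).** 7 is cut into enal 3, malonate 4 and peroxide 5. These two bonds are chosen because one amine catalyst can make both and set C6 and C7 together, next to the purchased C8 centre. The precursor is a five-carbon enal. The reaction must give the 6,7-syn, 7,8-anti triad.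

**C6=C7 of the enal.** 3 is the Wittig product of aldehyde 1 and formyl ylide 2. The reaction only has to be E-selective and leave the dioxolane centre alone.

## Roads not taken

Alternative 1: The cut is C5–C6 together with the lactone C12–O bond. In the forward step, a chromium/nickel-mediated reaction would add the (Z)-alkenyl iodide at C5 of open-chain iodo aldehyde A1 to its C6 aldehyde. The chromium alkoxide would then acylate on the C12 methyl ester, giving bicyclic lactone A2 with the ten-membered ring and the lactone made in one operation.
- Merits: the donor is a plain alkenyl iodide, the best-behaved class for this chemistry. Two rings form at once. C8 and C9 are in place beforehand, so the C9 question does not arise at ring closure.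
- Weak points: C6 is created in the ring closure with only C7 and the ring conformation to guide it. The aldehyde of A1 sits on C7, an enolisable centre, so epimerisation threatens. A1 must carry every other feature through a long linear build. A2 still lacks C13, so the complete molecule would face lactone enolate chemistry beside the angelate and the enoate.
- Comparison: the ring closure of A1 uses a more reliable chromium donor than that of 22, and this is conceded. Against it, the chosen plan fixes C6 and C7 together by a catalyst at the start, has the methylene group in place before the ring is closed, and lets nothing follow ring closure.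

Alternative 2: The cut is C4–C5 and C1–C10 through a cyclobutane. Irradiation of lactone-fused 2-carbomethoxycyclohexenone A3 with 1-methylcyclobutene A4 would give the cis-anti-cis tricyclic photoadduct A5. Heating would then open the central four-membered ring in the other direction to the cyclodecadiene.
- Merits: two carbon–carbon bonds form in one step. The ten-membered ring arises by fragmentation, without high dilution. C6–C8 come from the chiral pool.
- Weak points: the regiochemistry of addition of the unsymmetrical alkene A4 is open. The thermal opening of A5 is expected to give a cyclodeca-1,5-diene with one trans ring alkene, and such dienes undergo Cope rearrangement to divinylcyclohexanes at the temperatures needed; 23 needs both ring alkenes cis. The C9 ketone of A5 must still be reduced with control, C8 acylated and C13 added.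
- Comparison: this road has fewer bond-forming events and avoids a macrocyclisation, which is a real advantage. It leaves the alkene geometry to orbital symmetry and heat. The chosen plan sets each ring alkene by a stereodefined olefination (steps 3 and 8) and a coupling with retention (step 6).

Alternative 3: The cut is C2–C3. A strong amide base would deprotonate the C3 allylic sulfone of open-chain sulfone bromide A6, and the anion would displace the C2 allylic bromide to give cyclic sulfone A7.
- Merits: alkylation of sulfone-stabilised allyl anions is a proven way to ten-membered carbocycles. No lasting stereocentre is formed, and all four stereocentres of the target are set in the open chain.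
- Weak points: the strong base meets the angelate and the lactone α-protons. α- versus γ-alkylation and alkene migration are open. After closure come reductive removal of the sulfone next to an allylic system, conversion of the C14 silyl ether into the ester (deprotection, two oxidations, esterification) and α-methylenation: five or six steps on the complete ring.
- Comparison: the closure of A6 is arguably better precedented for such rings than the chromium closure of 22, and it has no C9 selectivity question. Against it, the chosen plan ends with the ring closure, has C13 and C14 in final form beforehand, and uses no strong base once the angelate is on.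

Key step: step 2

Assumption: C11 in 11 and 12 is a mixture of epimers and is left undefined, since it becomes sp2 in 13; locants C1–C15 are germacrane numbers.

## Route

Step 1
Reactants: 1 (R)-2,3-O-isopropylideneglyceraldehyde; 2 (triphenylphosphoranylidene)acetaldehyde
Product: 3 (E)-3-[(4S)-2,2-dimethyl-1,3-dioxolan-4-yl]prop-2-enal
Conditions: toluene, rt → 60 °C
Reagents that add atoms: none
Why: Wittig olefination with a formyl-stabilised ylide, which should give the E enal; the dioxolane centre is not touched (its descriptor changes from R to S only through the priority rules).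

Step 2
Reactants: 3 (E)-3-[(4S)-2,2-dimethyl-1,3-dioxolan-4-yl]prop-2-enal; 4 dimethyl malonate; 5 dibenzoyl peroxide
Product: 7 dimethyl 2-[(1R,2S)-2-(benzoyloxy)-1-[(4S)-2,2-dimethyl-1,3-dioxolan-4-yl]-3-oxopropyl]propanedioate, via Michael adduct 6 (not isolated)
Conditions: (S)-2-[diphenyl(trimethylsilyloxy)methyl]pyrrolidine (20 mol %), PhCO2H (20 mol %), 4, CH2Cl2, 0 °C; then 5, hydroquinone (10 mol %), 0 °C; crude 7 taken straight into step 3
Reagents that add atoms: none
Why: The secondary amine condenses with enal 3 to an E, s-trans iminium ion, malonate 4 adds to C7 (bond C7–C11), and the enamine of Michael adduct 6 then attacks the O–O bond of 5 at C6 (bond C6–O) before hydrolysis releases 7 and the catalyst. The closest known reactions are the amine-catalysed conjugate addition of malonates to enals and the amine-catalysed α-benzoyloxylation of aldehydes, joined here as an iminium–enamine sequence in one flask. No ring is closed. C7 is set by the catalyst: its diphenyl(silyloxy)methyl group covers one face of the iminium ion, so malonate should enter from the open face, which for the (S)-catalyst is the 7R adduct needed. C6 is set by the same group on the enamine: the peroxide should approach anti to it and give the 6S benzoate, with O6 and C11 syn in the zigzag drawing. The step needs the 6,7-syn, 7,8-anti triad; the E geometry of 3 ties both additions to the same face, and the C8 dioxolane, with its hydrogen eclipsing the alkene, is expected to favour attack anti to the C8–O bond, the same sense as the catalyst. Adding 5 only after 3 is consumed keeps the peroxide from oxidising the amine during the slower first stage, and 7 is not stored because α-acyloxy aldehydes epimerise easily.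

Step 3
Reactants: 7 dimethyl 2-[(1R,2S)-2-(benzoyloxy)-1-[(4S)-2,2-dimethyl-1,3-dioxolan-4-yl]-3-oxopropyl]propanedioate; 8 ethyltriphenylphosphonium iodide
Product: 9 dimethyl 2-[(1S,2S,3Z)-2-(benzoyloxy)-1-[(4S)-2,2-dimethyl-1,3-dioxolan-4-yl]-4-iodopent-3-en-1-yl]propanedioate
Conditions: 8, n-BuLi, THF, rt; I2, −78 °C; NaN(SiMe3)2, −78 → −20 °C; then 7, −78 → −20 °C
Reagents that add atoms: iodine, II
Why: Stork–Zhao-type Wittig olefination with the α-iodoethylidene ylide made in the flask; the unstabilised ylide reacts under kinetic control through the cis-oxaphosphetane, which places iodine cis to the C6 residue and gives the Z iodoalkene. Low temperature and one equivalent of ylide should leave the C6 benzoate centre and the malonate untouched.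

Step 4
Reactants: 9 dimethyl 2-[(1S,2S,3Z)-2-(benzoyloxy)-1-[(4S)-2,2-dimethyl-1,3-dioxolan-4-yl]-4-iodopent-3-en-1-yl]propanedioate
Product: 11 (4S,5S)-4-[(4S)-2,2-dimethyl-1,3-dioxolan-4-yl]-5-[(Z)-2-iodoprop-1-en-1-yl]-2-oxooxolane-3-carboxylic acid (C3 epimers), via hydroxy diacid 10 (not isolated)
Conditions: LiOH·H2O, THF/MeOH/H2O, 0 °C → rt; then 1 M HCl to pH 3, EtOAc, 0 °C → rt
Reagents that add atoms: lithium hydroxide, [Li+].[OH-]
Why: Saponification cleaves the benzoate and both methyl esters to hydroxy diacid 10, and acidification closes the γ-lactone by 5-exo-trig attack of O6 on one carboxyl group; C6 and C7 are not enolisable and are kept, while the C11 mixture disappears in step 5.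

Step 5
Reactants: 11 (4S,5S)-4-[(4S)-2,2-dimethyl-1,3-dioxolan-4-yl]-5-[(Z)-2-iodoprop-1-en-1-yl]-2-oxooxolane-3-carboxylic acid
Product: 13 (4S,5S)-4-[(4S)-2,2-dimethyl-1,3-dioxolan-4-yl]-5-[(Z)-2-iodoprop-1-en-1-yl]-3-methylideneoxolan-2-one, via Mannich base 12 (not isolated)
Conditions: (CH2O)n, Et2NH, EtOAc, 70 °C
Reagents that add atoms: formaldehyde (from paraformaldehyde), C=O
Why: Decarboxylative Mannich methylenation: the malonic-type C11–H of 11 is aminomethylated by the iminium ion from formaldehyde and diethylamine to Mannich base 12, which loses carbon dioxide and the amine on warming to leave the C11=C13 alkene; no stereocentre is formed and C7 beside it is not acidic.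

Step 6
Reactants: 13 (4S,5S)-4-[(4S)-2,2-dimethyl-1,3-dioxolan-4-yl]-5-[(Z)-2-iodoprop-1-en-1-yl]-3-methylideneoxolan-2-one; 14 [2-(1,3-dioxolan-2-yl)ethyl]zinc bromide
Product: 15 (4S,5R)-4-[(4S)-2,2-dimethyl-1,3-dioxolan-4-yl]-5-[(Z)-4-(1,3-dioxolan-2-yl)-2-methylbut-1-en-1-yl]-3-methylideneoxolan-2-one
Conditions: Pd(PPh3)4 (5 mol %), THF, 40 °C
Reagents that add atoms: none
Why: Negishi coupling of the alkenyl iodide with a primary alkylzinc reagent under zerovalent palladium catalysis goes with retention, so C3 takes the place of iodine cis to C6 and the Z C4=C5 alkene is fixed; the organozinc does not add to the lactone or to the methylene group.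

Step 7
Reactants: 15 (4S,5R)-4-[(4S)-2,2-dimethyl-1,3-dioxolan-4-yl]-5-[(Z)-4-(1,3-dioxolan-2-yl)-2-methylbut-1-en-1-yl]-3-methylideneoxolan-2-one
Product: 16 (Z)-5-[(2R,3R)-3-[(1S)-1,2-dihydroxyethyl]-4-methylidene-5-oxooxolan-2-yl]-4-methylpent-4-enal
Conditions: 1 M aq. HCl, THF, rt
Reagents that add atoms: water, O
Why: Acid-catalysed hydrolysis removes the acetonide and the dioxolane together, freeing the C8/C9 diol and the C1 aldehyde; dilute acid at room temperature is chosen because stronger acid or base could move the lactone from O6 to the free O8.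

Step 8
Reactants: 16 (Z)-5-[(2R,3R)-3-[(1S)-1,2-dihydroxyethyl]-4-methylidene-5-oxooxolan-2-yl]-4-methylpent-4-enal; 17 methyl (triphenylphosphoranylidene)acetate
Product: 18 methyl (2Z,6Z)-7-[(2R,3R)-3-[(1S)-1,2-dihydroxyethyl]-4-methylidene-5-oxooxolan-2-yl]-2-iodo-6-methylhepta-2,6-dienoate
Conditions: 17, N-iodosuccinimide (1.0 equiv), CH2Cl2, −20 °C; then 16, −20 °C → rt
Reagents that add atoms: N-iodosuccinimide, O=C1CCC(=O)N1I
Why: Wittig olefination with the stabilised iodo ylide formed from 17 and N-iodosuccinimide; as with other ester-stabilised ylides the ester ends up trans to the chain, which is the Z iodoenoate (iodine cis to C2). The succinimide anion released in the iodination serves as the base, so the diol and the methylene lactone meet no added base.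

Step 9
Reactants: 18 methyl (2Z,6Z)-7-[(2R,3R)-3-[(1S)-1,2-dihydroxyethyl]-4-methylidene-5-oxooxolan-2-yl]-2-iodo-6-methylhepta-2,6-dienoate
Product: 19 methyl (2Z,6Z)-7-[(2R,3R)-3-[(1S)-1-hydroxy-2-(triethylsilyloxy)ethyl]-4-methylidene-5-oxooxolan-2-yl]-2-iodo-6-methylhepta-2,6-dienoate
Conditions: Et3SiCl (1.05 equiv), imidazole, CH2Cl2, −78 → −40 °C
Reagents that add atoms: chlorotriethylsilane, CC[Si](Cl)(CC)CC
Why: Selective silylation of the primary C9 hydroxyl over the hindered secondary C8 hydroxyl with one equivalent of chlorosilane at low temperature.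

Step 10
Reactants: 19 methyl (2Z,6Z)-7-[(2R,3R)-3-[(1S)-1-hydroxy-2-(triethylsilyloxy)ethyl]-4-methylidene-5-oxooxolan-2-yl]-2-iodo-6-methylhepta-2,6-dienoate; 20 angelic acid [(Z)-2-methylbut-2-enoic acid]
Product: 21 methyl (2Z,6Z)-2-iodo-6-methyl-7-[(2R,3S)-3-[(1S)-1-[(Z)-2-methylbut-2-enoyloxy]-2-(triethylsilyloxy)ethyl]-4-methylidene-5-oxooxolan-2-yl]hepta-2,6-dienoate
Conditions: 20, 2,4,6-Cl3C6H2COCl, Et3N, toluene, rt, filter; then 19, toluene, 80 °C
Reagents that add atoms: none
Why: Yamaguchi-type esterification through the mixed anhydride of 20 with 2,4,6-trichlorobenzoic acid, which acylates the C8 hydroxyl at the unhindered angeloyl carbonyl; leaving out nucleophilic catalysts such as 4-(dimethylamino)pyridine avoids Z to E isomerisation to the tiglate, and filtering off the amine salt keeps base-promoted lactone migration to O8 low.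

Step 11
Reactants: 21 methyl (2Z,6Z)-2-iodo-6-methyl-7-[(2R,3S)-3-[(1S)-1-[(Z)-2-methylbut-2-enoyloxy]-2-(triethylsilyloxy)ethyl]-4-methylidene-5-oxooxolan-2-yl]hepta-2,6-dienoate
Product: 22 methyl (2Z,6Z)-2-iodo-6-methyl-7-[(2R,3S)-3-[(1S)-1-[(Z)-2-methylbut-2-enoyloxy]-2-oxoethyl]-4-methylidene-5-oxooxolan-2-yl]hepta-2,6-dienoate
Conditions: (COCl)2, DMSO, CH2Cl2, −78 → −40 °C; Et3N, −78 → 0 °C
Reagents that add atoms: none
Why: Swern oxidation: activated dimethyl sulfoxide cleaves primary triethylsilyl ethers and oxidises them to aldehydes in one operation, so the C9 alcohol is never free beside the C8 ester and cannot take up the angeloyl group; the aldehyde is used at once because the C8 centre α to it is epimerisable.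

Step 12
Reactants: 22 methyl (2Z,6Z)-2-iodo-6-methyl-7-[(2R,3S)-3-[(1S)-1-[(Z)-2-methylbut-2-enoyloxy]-2-oxoethyl]-4-methylidene-5-oxooxolan-2-yl]hepta-2,6-dienoate
Product: 23 target: methyl (1(10)E,4Z,6R,7S,8S,9S)-8-[(Z)-2-methylbut-2-enoyloxy]-9-hydroxy-12-oxogermacra-1(10),4,11(13)-trien-12,6-olid-14-oate (both ring alkenes with ring carbons cis)
Conditions: CrCl2 (10 equiv), NiCl2 (cat.), DMSO, rt, 3 mM, slow addition of 22
Reagents that add atoms: none
Why: Intramolecular Nozaki–Hiyama–Kishi reaction: zerovalent nickel inserts into the C10–I bond, transmetalation gives an alkenylchromium species that should keep the alkene geometry and add only to the aldehyde, closing the ten-membered ring at C9–C10 under high dilution. C9 is set in this ring closure: addition to the Si face of the aldehyde, with the C8 angelate and the lactone turned to the outside of the forming ring, gives the 9S (8,9-syn) alcohol, but the open-chain Felkin–Anh preference points to the other face, so the selectivity rests on the ring conformation.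

## Compound list

1 | (R)-2,3-O-isopropylideneglyceraldehyde | CC1(C)OC[C@@H](O1)C=O | starting material
2 | (triphenylphosphoranylidene)acetaldehyde | O=CC=P(c1ccccc1)(c1ccccc1)c1ccccc1 | starting material
3 | (E)-3-[(4S)-2,2-dimethyl-1,3-dioxolan-4-yl]prop-2-enal | O=C/C=C/[C@H]1COC(C)(C)O1 | intermediate
4 | dimethyl malonate | COC(=O)CC(=O)OC | starting material
5 | dibenzoyl peroxide | O=C(OOC(=O)c1ccccc1)c1ccccc1 | starting material
6 | Michael adduct, dimethyl 2-[(1R)-1-[(4S)-2,2-dimethyl-1,3-dioxolan-4-yl]-3-oxopropyl]propanedioate (not isolated) | O=CC[C@H](C(C(=O)OC)C(=O)OC)[C@H]1COC(C)(C)O1 | intermediate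
7 | dimethyl 2-[(1R,2S)-2-(benzoyloxy)-1-[(4S)-2,2-dimethyl-1,3-dioxolan-4-yl]-3-oxopropyl]propanedioate | O=C[C@@H](OC(=O)c1ccccc1)[C@H](C(C(=O)OC)C(=O)OC)[C@H]1COC(C)(C)O1 | intermediate
8 | ethyltriphenylphosphonium iodide | CC[P+](c1ccccc1)(c1ccccc1)c1ccccc1.[I-] | starting material
9 | dimethyl 2-[(1S,2S,3Z)-2-(benzoyloxy)-1-[(4S)-2,2-dimethyl-1,3-dioxolan-4-yl]-4-iodopent-3-en-1-yl]propanedioate | C/C(I)=C/[C@@H](OC(=O)c1ccccc1)[C@H](C(C(=O)OC)C(=O)OC)[C@H]1COC(C)(C)O1 | intermediate
10 | hydroxy diacid, 2-[(1S,2S,3Z)-1-[(4S)-2,2-dimethyl-1,3-dioxolan-4-yl]-2-hydroxy-4-iodopent-3-en-1-yl]propanedioic acid (not isolated) | C/C(I)=C/[C@@H](O)[C@H](C(C(=O)O)C(=O)O)[C@H]1COC(C)(C)O1 | intermediate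
11 | (4S,5S)-4-[(4S)-2,2-dimethyl-1,3-dioxolan-4-yl]-5-[(Z)-2-iodoprop-1-en-1-yl]-2-oxooxolane-3-carboxylic acid (C3 epimers) | C/C(I)=C/[C@H]1OC(=O)C(C(=O)O)[C@@H]1[C@H]2COC(C)(C)O2 | intermediate
12 | Mannich base, 3-(diethylaminomethyl) derivative of 11 (not isolated) | C/C(I)=C/[C@H]1OC(=O)C(CN(CC)CC)(C(=O)O)[C@@H]1[C@H]2COC(C)(C)O2 | intermediate
13 | (4S,5S)-4-[(4S)-2,2-dimethyl-1,3-dioxolan-4-yl]-5-[(Z)-2-iodoprop-1-en-1-yl]-3-methylideneoxolan-2-one | C/C(I)=C/[C@H]1OC(=O)C(=C)[C@@H]1[C@H]2COC(C)(C)O2 | intermediate
14 | [2-(1,3-dioxolan-2-yl)ethyl]zinc bromide | Br[Zn]CCC1OCCO1 | starting material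
15 | (4S,5R)-4-[(4S)-2,2-dimethyl-1,3-dioxolan-4-yl]-5-[(Z)-4-(1,3-dioxolan-2-yl)-2-methylbut-1-en-1-yl]-3-methylideneoxolan-2-one | C/C(CCC1OCCO1)=C/[C@H]2OC(=O)C(=C)[C@@H]2[C@H]3COC(C)(C)O3 | intermediate
16 | (Z)-5-[(2R,3R)-3-[(1S)-1,2-dihydroxyethyl]-4-methylidene-5-oxooxolan-2-yl]-4-methylpent-4-enal | C/C(CCC=O)=C/[C@H]1OC(=O)C(=C)[C@@H]1[C@H](O)CO | intermediate
17 | methyl (triphenylphosphoranylidene)acetate | COC(=O)C=P(c1ccccc1)(c1ccccc1)c1ccccc1 | starting material
18 | methyl (2Z,6Z)-7-[(2R,3R)-3-[(1S)-1,2-dihydroxyethyl]-4-methylidene-5-oxooxolan-2-yl]-2-iodo-6-methylhepta-2,6-dienoate | C/C(CC/C=C(\I)C(=O)OC)=C/[C@H]1OC(=O)C(=C)[C@@H]1[C@H](O)CO | intermediate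
19 | methyl (2Z,6Z)-7-[(2R,3R)-3-[(1S)-1-hydroxy-2-(triethylsilyloxy)ethyl]-4-methylidene-5-oxooxolan-2-yl]-2-iodo-6-methylhepta-2,6-dienoate | C/C(CC/C=C(\I)C(=O)OC)=C/[C@H]1OC(=O)C(=C)[C@@H]1[C@H](O)CO[Si](CC)(CC)CC | intermediate
20 | angelic acid, (Z)-2-methylbut-2-enoic acid | C/C=C(/C)C(=O)O | starting material
21 | methyl (2Z,6Z)-2-iodo-6-methyl-7-[(2R,3S)-3-[(1S)-1-[(Z)-2-methylbut-2-enoyloxy]-2-(triethylsilyloxy)ethyl]-4-methylidene-5-oxooxolan-2-yl]hepta-2,6-dienoate | C/C(CC/C=C(\I)C(=O)OC)=C/[C@H]1OC(=O)C(=C)[C@@H]1[C@H](OC(=O)/C(C)=C\C)CO[Si](CC)(CC)CC | intermediate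
22 | methyl (2Z,6Z)-2-iodo-6-methyl-7-[(2R,3S)-3-[(1S)-1-[(Z)-2-methylbut-2-enoyloxy]-2-oxoethyl]-4-methylidene-5-oxooxolan-2-yl]hepta-2,6-dienoate | C/C(CC/C=C(\I)C(=O)OC)=C/[C@H]1OC(=O)C(=C)[C@@H]1[C@H](OC(=O)/C(C)=C\C)C=O | intermediate
23 | CNP0305372.2, methyl (1(10)E,4Z,6R,7S,8S,9S)-8-angeloyloxy-9-hydroxy-12-oxogermacra-1(10),4,11(13)-trien-12,6-olid-14-oate | C=C1C(=O)O[C@@H]2/C=C(/C)CC/C=C(/C(=O)OC)[C@H](O)[C@@H](OC(=O)/C(C)=C\C)[C@@H]12 | target

## Step count and least certain steps

Total step count: 12. Longest linear sequence: 12 steps (1 to 23); all other building blocks (2, 4, 5, 8, 14, 17, 20) are commercial.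

**Step 2 (key step).**
- Risk: facial control in the conjugate addition may be eroded if the C8 dioxolane opposes the catalyst. Oxygenation of the hindered, β-branched enamine may be slow and poorly selective, while the peroxide oxidises the amine.
- Fallback: the two stages are separated, so that each centre gets its own catalyst. Setting out from 3, the malonate addition is run alone with the amine that gives the best C7 selectivity, and Michael adduct 6 is isolated. C6 is then oxygenated in a second operation with a different amine, (S)-2-(triphenylmethyl)pyrrolidine, and 5, coming back to the route at 7. This fallback makes no compound outside the list (F0).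

**Step 12.**
- Risk: addition may go to the wrong face of the C9 aldehyde, since the open-chain preference favours the 8,9-anti alcohol. The ester-bearing alkenylchromium may lose its geometry. The angeloyl group may shift to the new alkoxide.
- Fallback: C9 is set by reagent-controlled reduction instead of by the C–C bond formation. Setting out from 22, the closure is accepted with either facial outcome. The 9R alcohol F1 is oxidised with Dess–Martin periodinane to the C9 ketone F2. Corey–Bakshi–Shibata reduction, with the oxazaborolidine enantiomer that delivers hydride to the Re face of the ketone, then returns to the route at 23.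

**Step 3.**
- Risk: the basic ylide may take the malonate proton or enolise the α-benzoyloxy aldehyde, with epimerisation at C6 and low conversion. Z selectivity may erode.
- Fallback: setting out from 7, a Ramirez olefination (CBr4, PPh3, CH2Cl2, 0 °C, no base) gives the 1,1-dibromoalkene F3. Trans-selective Negishi monomethylation (MeZnCl, PdCl2(DPEphos), THF) gives the (Z)-bromoalkene F4. Copper-catalysed halogen exchange (CuI, NaI, trans-N,N'-dimethylcyclohexane-1,2-diamine, dioxane, 110 °C) with retention comes back to the route at 9.

**Step 4.**
- Risk: hydrolysis of the hindered malonate may be incomplete. The acetonide may be lost during the acidification that closes the lactone.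
- Fallback: the lactone is closed under base before any ester is hydrolysed. Setting out from 9, K2CO3 in MeOH removes the benzoate by methanolysis, and the C6 alkoxide closes on one malonate ester to give the methyl ester lactone F5. Its remaining methyl ester is cleaved with Me3SnOH (1,2-dichloroethane, 70 °C), coming back to the route at 11.

**Step 11.**
- Risk: silyl ether cleavage under the Swern conditions may be incomplete. The amine may epimerise the α-acyloxy aldehyde at C8.
- Fallback: setting out from 21, the silyl ether is removed with HF·pyridine (THF/pyridine, 0 °C) to give the primary alcohol F6. This is oxidised at once with Dess–Martin periodinane buffered with NaHCO3, coming back to the route at 22.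

Further compounds

F0 | step 2 | none | none
F1 | step 12 | 9-epi-23, the 9R alcohol | C=C1C(=O)O[C@@H]2/C=C(/C)CC/C=C(/C(=O)OC)[C@@H](O)[C@@H](OC(=O)/C(C)=C\C)[C@@H]12
F2 | step 12 | C9 ketone of 23 | C=C1C(=O)O[C@@H]2/C=C(/C)CC/C=C(/C(=O)OC)C(=O)[C@@H](OC(=O)/C(C)=C\C)[C@@H]12
F3 | step 3 | 1,1-dibromoalkene, dimethyl 2-[(1S,2S)-2-(benzoyloxy)-4,4-dibromo-1-[(4S)-2,2-dimethyl-1,3-dioxolan-4-yl]but-3-en-1-yl]propanedioate | BrC(Br)=C[C@@H](OC(=O)c1ccccc1)[C@H](C(C(=O)OC)C(=O)OC)[C@H]1COC(C)(C)O1
F4 | step 3 | (Z)-bromoalkene, bromo analogue of 9 | C/C(Br)=C/[C@@H](OC(=O)c1ccccc1)[C@H](C(C(=O)OC)C(=O)OC)[C@H]1COC(C)(C)O1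
F5 | step 4 | methyl ester lactone, methyl ester of 11 | C/C(I)=C/[C@H]1OC(=O)C(C(=O)OC)[C@@H]1[C@H]2COC(C)(C)O2
F6 | step 11 | primary alcohol, desilylated 21 | C/C(CC/C=C(\I)C(=O)OC)=C/[C@H]1OC(=O)C(=C)[C@@H]1[C@H](OC(=O)/C(C)=C\C)CO
A1 | alternative 1 | open-chain (Z)-C5 iodide with C6 aldehyde and C12 methyl ester | I/C=C(/C)CC/C=C(/C(=O)OC)[C@H](O[Si](C)(C)C(C)(C)C)[C@@H](OC(=O)/C(C)=C\C)[C@H](C=O)CC(=O)OC
A2 | alternative 1 | bicyclic lactone lacking the C13 methylene, C9 tert-butyldimethylsilyl ether | C1C(=O)O[C@@H]2/C=C(/C)CC/C=C(/C(=O)OC)[C@H](O[Si](C)(C)C(C)(C)C)[C@@H](OC(=O)/C(C)=C\C)[C@@H]12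
A3 | alternative 2 | lactone-fused 2-carbomethoxycyclohexenone, C8 triethylsilyl ether | C1C(=O)O[C@@H]2C=C(C(=O)OC)C(=O)[C@@H](O[Si](CC)(CC)CC)[C@@H]12
A4 | alternative 2 | 1-methylcyclobutene | CC1=CCC1
A5 | alternative 2 | cis-anti-cis tricyclic photoadduct | C1C(=O)O[C@@H]2[C@H]3[C@@](C(=O)OC)(C(=O)[C@@H](O[Si](CC)(CC)CC)[C@@H]12)[C@@H]4CC[C@]34C
A6 | alternative 3 | open-chain C3 phenyl sulfone with C2 allylic bromide | O=S(=O)(c1ccccc1)C/C(C)=C\[C@H]2OC(=O)C[C@@H]2[C@H](OC(=O)/C(C)=C\C)[C@@H](O[Si](C)(C)C(C)(C)C)/C(CO[Si](CC)(CC)CC)=C\CBr
A7 | alternative 3 | ten-membered ring with C3 sulfone (one C3 epimer drawn) | C1C(=O)O[C@@H]2/C=C(/C)[C@@H](S(=O)(=O)c3ccccc3)C/C=C(/CO[Si](CC)(CC)CC)[C@H](O[Si](C)(C)C(C)(C)C)[C@@H](OC(=O)/C(C)=C\C)[C@@H]12
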